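**Target:** (1R,2R)-1-(4-hydroxy-3,5-dimethoxyphenyl)-2-[4-(3-hydroxypropyl)-2,6-dimethoxyphenoxy]propane-1,3-diol, the threo (7R,8R) 8-O-4' neolignan. Chain carbons are called C7 (benzylic carbinol), C8 (aryloxy-bearing) and C9 (CH2OH).

**Retrosynthetic overview**
1. Target ⇐ triol protected as benzyl ether (ring A phenol) and TBS ether (side-chain alcohol); deprotection last (Bu4NF, then H2 over Pd/C).
2. C9 alcohol ⇐ hydride cleavage of an N-acyl oxazolidinone, whose imide carbonyl becomes CH2OH.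
3. C7–C8 bond ⇐ Evans boron syn-aldol of the (aryloxy)acetyl imide of (S)-4-benzyl-1,3-oxazolidin-2-one with 4-O-benzylsyringaldehyde; both stereocentres are set here.
4. Imide ⇐ 4-allyl-2,6-dimethoxyphenol by O-alkylation with ethyl bromoacetate, hydroboration–oxidation, silylation, saponification and N-acylation.
5. No ring is constructed: ring A is bought as syringaldehyde, ring B as 4-allyl-2,6-dimethoxyphenol.

Assumption: 4-allyl-2,6-dimethoxyphenol, syringaldehyde, ethyl bromoacetate and (S)-4-benzyl-1,3-oxazolidin-2-one are taken as cheap catalogue chemicals.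

**Route**

Step 1
Reactants: 1 4-allyl-2,6-dimethoxyphenol; 2 ethyl bromoacetate
Product: 3 ethyl 2-(4-allyl-2,6-dimethoxyphenoxy)acetate
Conditions: K2CO3, acetone, reflux
Reagents that add atoms: none
Why: Williamson ether synthesis, in which the phenoxide displaces bromide from the activated α-bromo ester by SN2; no stereocentre is involved.

Step 2
Reactants: 3 ethyl 2-(4-allyl-2,6-dimethoxyphenoxy)acetate
Product: 5 ethyl 2-[4-(3-hydroxypropyl)-2,6-dimethoxyphenoxy]acetate, via B-alkyl-9-BBN adduct 4 (not isolated)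
Conditions: 9-BBN, THF, 0 °C to rt; then 30% H2O2, aq. NaOAc, 0 °C to rt
Reagents that add atoms: 9-borabicyclo[3.3.1]nonane (9-BBN), B1C2CCCC1CCC2 (its boron unit stays only in 4); hydrogen peroxide, OO
Why: Brown hydroboration–oxidation, in which 9-BBN adds anti-Markovnikov to the terminal alkene without reducing the ester and the acetate-buffered peroxide oxidises the C–B bond without saponification.

Step 3
Reactants: 5 ethyl 2-[4-(3-hydroxypropyl)-2,6-dimethoxyphenoxy]acetate
Product: 6 ethyl 2-{4-[3-(tert-butyldimethylsilyloxy)propyl]-2,6-dimethoxyphenoxy}acetate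
Conditions: TBSCl, imidazole, CH2Cl2, 0 °C to rt
Reagents that add atoms: tert-butyldimethylsilyl chloride (TBSCl), CC(C)(C)[Si](C)(C)Cl
Why: Silyl ether protection of the only free hydroxyl, so that it cannot consume boron triflate or be acylated later.

Step 4
Reactants: 6 ethyl 2-{4-[3-(tert-butyldimethylsilyloxy)propyl]-2,6-dimethoxyphenoxy}acetate
Product: 8 2-{4-[3-(tert-butyldimethylsilyloxy)propyl]-2,6-dimethoxyphenoxy}acetic acid, via lithium carboxylate 7 (not isolated)
Conditions: LiOH·H2O, THF/H2O, 0 °C to rt; then cold 0.5 M HCl to pH 3–4, immediate extraction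
Reagents that add atoms: lithium hydroxide, [Li+].[OH-]
Why: Ester saponification of an activated aryloxyacetate, which is fast under conditions (and a brief cold pH 3–4 acidification) that a primary TBS ether tolerates.

Step 5
Reactants: 8 2-{4-[3-(tert-butyldimethylsilyloxy)propyl]-2,6-dimethoxyphenoxy}acetic acid; 9 (4S)-4-benzyl-1,3-oxazolidin-2-one
Product: 11 (4S)-4-benzyl-3-(2-{4-[3-(tert-butyldimethylsilyloxy)propyl]-2,6-dimethoxyphenoxy}acetyl)-1,3-oxazolidin-2-one, via pivalic mixed anhydride 10 (not isolated)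
Conditions: PivCl, Et3N, THF, −20 °C; then LiCl, 9, −20 °C to rt
Reagents that add atoms: pivaloyl chloride, CC(C)(C)C(=O)Cl (its atoms stay only in 10)
Why: N-acylation through a mixed anhydride, in which the LiCl-activated oxazolidinone attacks the unhindered aryloxyacetyl carbonyl and not the pivaloyl one; the auxiliary stereocentre is untouched.

Step 6
Reactants: 12 syringaldehyde (4-hydroxy-3,5-dimethoxybenzaldehyde)
Product: 13 4-(benzyloxy)-3,5-dimethoxybenzaldehyde
Conditions: BnBr, K2CO3, DMF, 60 °C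
Reagents that add atoms: benzyl bromide, BrCc1ccccc1
Why: Williamson etherification masks the acidic phenol as a benzyl ether that survives the aldol and hydride steps and is removable under neutral conditions.

Step 7
Reactants: 11 (4S)-4-benzyl-3-(2-{4-[3-(tert-butyldimethylsilyloxy)propyl]-2,6-dimethoxyphenoxy}acetyl)-1,3-oxazolidin-2-one; 13 4-(benzyloxy)-3,5-dimethoxybenzaldehyde
Product: 16 (4S)-4-benzyl-3-[(2S,3R)-3-[4-(benzyloxy)-3,5-dimethoxyphenyl]-2-{4-[3-(tert-butyldimethylsilyloxy)propyl]-2,6-dimethoxyphenoxy}-3-hydroxypropanoyl]-1,3-oxazolidin-2-one, via Z-dibutylboron enolate 14 (not isolated), via dibutylboron aldolate 15 (not isolated)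
Conditions: Bu2BOTf, i-Pr2NEt, CH2Cl2, −78 to 0 °C; then 13, −78 to 0 °C; then pH 7 buffer (NaH2PO4/Na2HPO4), MeOH, 30% H2O2, 0 °C
Reagents that add atoms: dibutylboron triflate, CCCCB(CCCC)OS(=O)(=O)C(F)(F)F (its atoms stay only in 14 and 15)
Why: Evans syn-aldol, in which soft enolisation gives the Z boron enolate and a closed Zimmerman–Traxler chair with the oxazolidinone dipole opposed to the enolate C–O bond sends the aldehyde to the enolate face away from the benzyl group, setting (2S,3R), the later 8R and 7R centres, in one step.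

Step 8
Reactants: 16 the syn-aldol adduct
Product: 17 (1R,2R)-1-[4-(benzyloxy)-3,5-dimethoxyphenyl]-2-{4-[3-(tert-butyldimethylsilyloxy)propyl]-2,6-dimethoxyphenoxy}propane-1,3-diol
Conditions: LiBH4, H2O (1 equiv), THF, 0 °C
Reagents that add atoms: none
Why: Reductive cleavage of the N-acyl oxazolidinone by hydride attack at the exocyclic carbonyl gives the primary alcohol and returns the auxiliary; no bond at a stereocentre is touched, and the descriptor of the aryloxy carbon changes from S to R only because CH2OH ranks below the carbinol carbon.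

Step 9
Reactants: 17 the benzyl- and TBS-protected diol
Product: 18 (1R,2R)-1-[4-(benzyloxy)-3,5-dimethoxyphenyl]-2-[4-(3-hydroxypropyl)-2,6-dimethoxyphenoxy]propane-1,3-diol
Conditions: Bu4NF, THF, 0 °C to rt
Reagents that add atoms: none
Why: Fluoride-mediated desilylation, done while the phenol is still benzylated so that the basic medium cannot open a quinone methide pathway at C7.

Step 10
Reactants: 18 the O-benzyl triol
Product: 19 (1R,2R)-1-(4-hydroxy-3,5-dimethoxyphenyl)-2-[4-(3-hydroxypropyl)-2,6-dimethoxyphenoxy]propane-1,3-diol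
Conditions: H2 (1 atm), 10% Pd/C, EtOAc, rt, stopped when 18 is consumed
Reagents that add atoms: none
Why: Catalytic hydrogenolysis of a phenolic benzyl ether is fast under neutral conditions that leave the benzylic secondary alcohol intact and cannot epimerise C7 as acid would.

**Compound list**
1 | 4-allyl-2,6-dimethoxyphenol | C=CCc1cc(OC)c(O)c(OC)c1 | starting material
2 | ethyl bromoacetate | CCOC(=O)CBr | starting material
3 | ethyl 2-(4-allyl-2,6-dimethoxyphenoxy)acetate | CCOC(=O)COc1c(OC)cc(CC=C)cc1OC | intermediate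
4 | ethyl 2-{4-[3-(9-borabicyclo[3.3.1]nonan-9-yl)propyl]-2,6-dimethoxyphenoxy}acetate (B-alkyl-9-BBN adduct) | CCOC(=O)COc1c(OC)cc(CCCB2C3CCCC2CCC3)cc1OC | intermediate
5 | ethyl 2-[4-(3-hydroxypropyl)-2,6-dimethoxyphenoxy]acetate | CCOC(=O)COc1c(OC)cc(CCCO)cc1OC | intermediate
6 | ethyl 2-{4-[3-(tert-butyldimethylsilyloxy)propyl]-2,6-dimethoxyphenoxy}acetate | CCOC(=O)COc1c(OC)cc(CCCO[Si](C)(C)C(C)(C)C)cc1OC | intermediate
7 | lithium 2-{4-[3-(tert-butyldimethylsilyloxy)propyl]-2,6-dimethoxyphenoxy}acetate | [Li+].[O-]C(=O)COc1c(OC)cc(CCCO[Si](C)(C)C(C)(C)C)cc1OC | intermediate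
8 | 2-{4-[3-(tert-butyldimethylsilyloxy)propyl]-2,6-dimethoxyphenoxy}acetic acid | OC(=O)COc1c(OC)cc(CCCO[Si](C)(C)C(C)(C)C)cc1OC | intermediate
9 | (4S)-4-benzyl-1,3-oxazolidin-2-one | O=C1N[C@@H](Cc2ccccc2)CO1 | starting material
10 | mixed anhydride of acid 8 with pivalic acid | CC(C)(C)C(=O)OC(=O)COc1c(OC)cc(CCCO[Si](C)(C)C(C)(C)C)cc1OC | intermediate
11 | (4S)-4-benzyl-3-(2-{4-[3-(tert-butyldimethylsilyloxy)propyl]-2,6-dimethoxyphenoxy}acetyl)-1,3-oxazolidin-2-one | O=C(COc1c(OC)cc(CCCO[Si](C)(C)C(C)(C)C)cc1OC)N1[C@@H](Cc2ccccc2)COC1=O | intermediate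
12 | syringaldehyde (4-hydroxy-3,5-dimethoxybenzaldehyde) | COc1cc(C=O)cc(OC)c1O | starting material
13 | 4-(benzyloxy)-3,5-dimethoxybenzaldehyde | COc1cc(C=O)cc(OC)c1OCc1ccccc1 | intermediate
14 | Z dibutylboron enolate of imide 11 (O–B and aryloxy group cis on the C=C) | CCCCB(CCCC)O/C(=C\Oc1c(OC)cc(CCCO[Si](C)(C)C(C)(C)C)cc1OC)N1[C@@H](Cc2ccccc2)COC1=O | intermediate
15 | O-dibutylboryl aldolate of adduct 16 (2S,3R) | COc1cc([C@@H](OB(CCCC)CCCC)[C@@H](C(=O)N2[C@@H](Cc3ccccc3)COC2=O)Oc2c(OC)cc(CCCO[Si](C)(C)C(C)(C)C)cc2OC)cc(OC)c1OCc1ccccc1 | intermediate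
16 | (4S)-4-benzyl-3-[(2S,3R)-3-[4-(benzyloxy)-3,5-dimethoxyphenyl]-2-{4-[3-(tert-butyldimethylsilyloxy)propyl]-2,6-dimethoxyphenoxy}-3-hydroxypropanoyl]-1,3-oxazolidin-2-one | COc1cc([C@@H](O)[C@@H](C(=O)N2[C@@H](Cc3ccccc3)COC2=O)Oc2c(OC)cc(CCCO[Si](C)(C)C(C)(C)C)cc2OC)cc(OC)c1OCc1ccccc1 | intermediate
17 | (1R,2R)-1-[4-(benzyloxy)-3,5-dimethoxyphenyl]-2-{4-[3-(tert-butyldimethylsilyloxy)propyl]-2,6-dimethoxyphenoxy}propane-1,3-diol | COc1cc([C@@H](O)[C@@H](CO)Oc2c(OC)cc(CCCO[Si](C)(C)C(C)(C)C)cc2OC)cc(OC)c1OCc1ccccc1 | intermediate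
18 | (1R,2R)-1-[4-(benzyloxy)-3,5-dimethoxyphenyl]-2-[4-(3-hydroxypropyl)-2,6-dimethoxyphenoxy]propane-1,3-diol | COc1cc([C@@H](O)[C@@H](CO)Oc2c(OC)cc(CCCO)cc2OC)cc(OC)c1OCc1ccccc1 | intermediate
19 | (1R,2R)-1-(4-hydroxy-3,5-dimethoxyphenyl)-2-[4-(3-hydroxypropyl)-2,6-dimethoxyphenoxy]propane-1,3-diol | COc1cc([C@@H](O)[C@@H](CO)Oc2c(OC)cc(CCCO)cc2OC)cc(OC)c1O | target

**Summary**
Total steps: 10. Longest linear sequence: 9 steps (steps 1, 2, 3, 4, 5, 7, 8, 9, 10, from phenol 1); step 6 is a one-step side branch.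

**Steps most likely to fail, with fallbacks**

Step 7 (boron aldol). The hindered, oxygen-rich 2,6-dimethoxyphenoxy group may slow enolisation or erode the syn selectivity. The fallback sets out from acid 8 and comes back to the route at diol 17. Acid 8 is activated as mixed anhydride 10 as in step 5 but trapped with (S)-4-benzyl-1,3-oxazolidine-2-thione (LiCl, Et3N) to give the N-acyl oxazolidinethione F1. TiCl4, i-Pr2NEt and N-methyl-2-pyrrolidinone in CH2Cl2 at −78 °C convert it into the Z trichlorotitanium enolate F2. This adds to aldehyde 13 through the titanium aldolate F3 and, after NH4Cl work-up, gives the syn adduct F4 with the same (2S,3R) configuration. NaBH4 in THF/H2O at 0 °C cleaves the labile thioimide directly to diol 17.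

Step 8 (reductive removal of the auxiliary). The free β-hydroxy imide of an aryl aldehyde can undergo retro-aldol or C8 epimerisation under basic hydride conditions. The fallback sets out from adduct 16 and comes back at triol 18. TESOTf and 2,6-lutidine in CH2Cl2 at −78 °C cap the benzylic hydroxyl as the triethylsilyl ether F5, which cannot undergo retro-aldol. LiBH4 (THF, H2O 1 equiv, 0 °C) then gives the primary alcohol F6. Excess Bu4NF in THF removes both silyl groups and delivers 18.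

Step 2 (hydroboration next to the ester). The activated aryloxyacetate may partly hydrolyse during the oxidative work-up. The fallback sets out from allyl ester 3 and comes back at lithium carboxylate 7, just before acid 8. The same 9-BBN hydroboration (through 4) is finished with aqueous LiOH and 30% H2O2, which oxidises the C–B bond and saponifies the ester in one pot to the lithium salt of the hydroxy acid F7. Acidification gives 2-[4-(3-hydroxypropyl)-2,6-dimethoxyphenoxy]acetic acid F8. TBSCl (2.5 equiv) and imidazole in DMF silylate both the alcohol and the acid to the silyl ether silyl ester F9. LiOH (1 equiv, THF/H2O, 0 °C) cleaves only the silyl ester and lands on 7, which is acidified as in step 4.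

**Further compounds**
F1 | step 7 | (4S)-4-benzyl-3-(2-{4-[3-(tert-butyldimethylsilyloxy)propyl]-2,6-dimethoxyphenoxy}acetyl)-1,3-oxazolidine-2-thione | O=C(COc1c(OC)cc(CCCO[Si](C)(C)C(C)(C)C)cc1OC)N1[C@@H](Cc2ccccc2)COC1=S
F2 | step 7 | Z trichlorotitanium enolate of F1 | Cl[Ti](Cl)(Cl)O/C(=C\Oc1c(OC)cc(CCCO[Si](C)(C)C(C)(C)C)cc1OC)N1[C@@H](Cc2ccccc2)COC1=S
F3 | step 7 | O-trichlorotitanium aldolate of F4 (2S,3R) | COc1cc([C@@H](O[Ti](Cl)(Cl)Cl)[C@@H](C(=O)N2[C@@H](Cc3ccccc3)COC2=S)Oc2c(OC)cc(CCCO[Si](C)(C)C(C)(C)C)cc2OC)cc(OC)c1OCc1ccccc1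
F4 | step 7 | (4S)-4-benzyl-3-[(2S,3R)-3-[4-(benzyloxy)-3,5-dimethoxyphenyl]-2-{4-[3-(tert-butyldimethylsilyloxy)propyl]-2,6-dimethoxyphenoxy}-3-hydroxypropanoyl]-1,3-oxazolidine-2-thione | COc1cc([C@@H](O)[C@@H](C(=O)N2[C@@H](Cc3ccccc3)COC2=S)Oc2c(OC)cc(CCCO[Si](C)(C)C(C)(C)C)cc2OC)cc(OC)c1OCc1ccccc1
F5 | step 8 | (4S)-4-benzyl-3-[(2S,3R)-3-[4-(benzyloxy)-3,5-dimethoxyphenyl]-2-{4-[3-(tert-butyldimethylsilyloxy)propyl]-2,6-dimethoxyphenoxy}-3-(triethylsilyloxy)propanoyl]-1,3-oxazolidin-2-one | COc1cc([C@@H](O[Si](CC)(CC)CC)[C@@H](C(=O)N2[C@@H](Cc3ccccc3)COC2=O)Oc2c(OC)cc(CCCO[Si](C)(C)C(C)(C)C)cc2OC)cc(OC)c1OCc1ccccc1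
F6 | step 8 | (2R,3R)-3-[4-(benzyloxy)-3,5-dimethoxyphenyl]-2-{4-[3-(tert-butyldimethylsilyloxy)propyl]-2,6-dimethoxyphenoxy}-3-(triethylsilyloxy)propan-1-ol | COc1cc([C@@H](O[Si](CC)(CC)CC)[C@@H](CO)Oc2c(OC)cc(CCCO[Si](C)(C)C(C)(C)C)cc2OC)cc(OC)c1OCc1ccccc1
F7 | step 2 | lithium 2-[4-(3-hydroxypropyl)-2,6-dimethoxyphenoxy]acetate | [Li+].[O-]C(=O)COc1c(OC)cc(CCCO)cc1OC
F8 | step 2 | 2-[4-(3-hydroxypropyl)-2,6-dimethoxyphenoxy]acetic acid | OC(=O)COc1c(OC)cc(CCCO)cc1OC
F9 | step 2 | tert-butyldimethylsilyl 2-{4-[3-(tert-butyldimethylsilyloxy)propyl]-2,6-dimethoxyphenoxy}acetate | CC(C)(C)[Si](C)(C)OC(=O)COc1c(OC)cc(CCCO[Si](C)(C)C(C)(C)C)cc1OC
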